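**Retrosynthetic overview**
Numbering: ring C1 (CMe2), C2 (CHBr), C3 (CH2), C4 (CHCl), C5 (alkylidene carbon), C6 (CHCl); side chain C7 (=CH), C8 (CH2Br). The plan rests on the C2–Br stereocentre beside quaternary C1 of the only carbocycle. C2 enters as the sp2 C–Br carbon of an enal and becomes stereogenic as the six-membered ring forms.
Target ⇒ ene-1,4-diol (C8–OH to Br; C4–OH to Cl with inversion) ⇒ butenolide C4–O–C8(=O)–C7=C5, whose five-membered ring forces C8 cis to C4 ⇒ intramolecular HWE of a C4 phosphonoacetate on a C5 ketone.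
α-Chloro ketone ⇒ anti opening by chloride at C6 of a C5–C6 epoxide placed syn to C4–OH ⇒ cis-5-bromo-4,4-dimethylcyclohex-2-enol ⇒ (CHO to CH3, C4=O to OH) 5-bromo-4-formyl-4-methylcyclohex-2-enone.
Enone ⇒ enantioselective [4+2] of 1-methoxy-3-silyloxybutadiene with (E)-3-bromo-2-methylacrolein (bonds C1–C6 and C2–C3). Ring order: carbocycle (step 5), transient epoxide (step 9, opened in step 10), temporary butenolide (step 13, opened in step 14).

Key step: step 5

Assumption: the sense of induction in step 5 is taken from the formyl C–H···O binding model of oxazaborolidinium–enal complexes, which points to the (3aR) catalyst for 2S; if the sense is opposite, the (3aS) catalyst is used and nothing else changes.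

Step 1
Reactants: 1 methyl methacrylate
Product: 2 methyl 2,3-dibromo-2-methylpropanoate (racemic)
Conditions: Br2 (1.05 equiv), CH2Cl2, 0 °C → rt
Reagents that add atoms: bromine, BrBr
Why: Electrophilic anti dibromination of the acrylate C=C is clean at low temperature, and the racemic centre it creates is destroyed in step 2.

Step 2
Reactants: 2 methyl 2,3-dibromo-2-methylpropanoate
Product: 3 methyl (E)-3-bromo-2-methylprop-2-enoate
Conditions: DBU (1.2 equiv), Et2O, 0 °C → rt; distillation
Reagents that add atoms: none
Why: E2 dehydrobromination removes the more acidic CH2Br hydrogen together with the tertiary α-bromide, and the isomer with bromine trans to the ester (E) should be favoured sterically and on equilibration, any Z isomer being removed by distillation.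

Step 3
Reactants: 3 methyl (E)-3-bromo-2-methylprop-2-enoate
Product: 4 (E)-3-bromo-2-methylprop-2-en-1-ol
Conditions: i-Bu2AlH (2.3 equiv), CH2Cl2, −78 → 0 °C; aq. potassium sodium tartrate
Reagents that add atoms: none
Why: 1,2-Reduction of an α,β-unsaturated ester with i-Bu2AlH ends at the allylic alcohol and leaves the vinylic C–Br bond and the E geometry untouched.

Step 4
Reactants: 4 (E)-3-bromo-2-methylprop-2-en-1-ol
Product: 5 (E)-3-bromo-2-methylacrolein
Conditions: MnO2 (activated, 15 equiv), CH2Cl2, rt; filtration, cold concentration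
Reagents that add atoms: none
Why: Allylic alcohol oxidation on MnO2 is neutral and heterogeneous, so the volatile enal should form without E/Z isomerisation or over-oxidation.

Step 5
Reactants: 5 (E)-3-bromo-2-methylacrolein; 6 trans-1-methoxy-3-(trimethylsilyloxy)buta-1,3-diene
Product: 8 (1R,6S)-6-bromo-1-methyl-4-oxocyclohex-2-ene-1-carbaldehyde (5-bromo-4-formyl-4-methylcyclohex-2-enone; Br trans to CHO), via silyl enol ether cycloadduct 7 (not isolated)
Conditions: (3aR)-1-(2-methylphenyl)-3,3-diphenyltetrahydro-1H,3H-pyrrolo[1,2-c][1,3,2]oxazaborole (20 mol %), (CF3SO2)2NH (18 mol %), CH2Cl2, −78 °C, 6 (1.5 equiv) added slowly; then 1 M aq. HCl, THF, 0 °C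
Reagents that add atoms: none
Why: The cationic boron Lewis acid binds the formyl oxygen of 5, helped by a formyl C–H···O contact that locks the s-trans enal, and the electron-rich diene 6 adds in a concerted, suprafacial but strongly asynchronous [4+2] process in which the C2–C3 bond (diene CH2 terminus to the bromine-bearing β-carbon) runs ahead of the C1–C6 bond. The closest known reactions are oxazaborolidinium-catalysed enantioselective Diels–Alder additions of 2-substituted and 2,3-disubstituted enals to silyloxy dienes, and the thermal addition of 6 to methacrolein. The single carbocycle is closed by the intermolecular cycloaddition itself, both new σ bonds arising in one six-centre transition state. The E geometry of 5 is carried into the trans relation of C2–Br and the C1 formyl group, the absolute configuration of C1 and C2 (2S) is fixed by the catalyst aryl group that covers one face of the bound enal, and the C6 methoxy centre (endo mode, cis to formyl) does not matter because it is erased. The step needs regioselectivity, secured by the matched polarisation of 6 (largest HOMO coefficient at its CH2 terminus) and 5 (largest LUMO coefficient at C2), and C=C over C=O periselectivity, which rests on the two-point binding that holds the formyl carbon against the catalyst while the C=C face stays open. Dilute acid then lets the silyl enol ether expel the C6 methoxy group vinylogously, so the C4 enone forms without enolisation toward C3 and the β-bromide stays in place.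

Step 6
Reactants: 8 (1R,6S)-6-bromo-1-methyl-4-oxocyclohex-2-ene-1-carbaldehyde
Product: 9 aldehyde tosylhydrazone of 8 (E C=N, enone intact)
Conditions: TsNHNH2 (1.0 equiv), THF, 0 °C → rt
Reagents that add atoms: p-toluenesulfonyl hydrazide, Cc1ccc(cc1)S(=O)(=O)NN
Why: Hydrazone formation with one equivalent of reagent picks the aldehyde over the less electrophilic conjugated ketone and needs neither acid nor base, which spares the β-bromo ketone.

Step 7
Reactants: 9 aldehyde tosylhydrazone of 8
Product: 10 allylic alcohol tosylhydrazone (C4–OH cis to C2–Br)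
Conditions: CeCl3·7H2O (1.2 equiv), NaBH4 (1.2 equiv), MeOH, −78 °C
Reagents that add atoms: none
Why: Luche 1,2-reduction is fast in a weakly acidic medium, so HBr loss and C=N reduction should not compete, and hydride arrives on the face opposite the C2 bromine (as with 5-substituted cyclohexenones such as carvone), which sets C4–OH cis to C2–Br.

Step 8
Reactants: 10 allylic alcohol tosylhydrazone
Product: 13 (1R,5S)-5-bromo-4,4-dimethylcyclohex-2-en-1-ol, via borylated tosylhydrazine 11 (not isolated), via monoalkyl diazene 12 (not isolated)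
Conditions: catecholborane (3 equiv), CHCl3, −10 → 0 °C; then NaOAc·3H2O (4 equiv), rt → reflux
Reagents that add atoms: none
Why: This mild variant of the Caglioti tosylhydrazone reduction hydroborates C=N, loses sulfinate to a monoalkyl diazene and extrudes N2 to leave the second C1 methyl under conditions that touch neither the hindered secondary bromide nor the alkene (loss of N2 is the one event the neighbouring C5=C6 bond could divert, hence the protic, hydrogen-donor-rich medium).

Step 9
Reactants: 13 (1R,5S)-5-bromo-4,4-dimethylcyclohex-2-en-1-ol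
Product: 14 (1R,2R,4S,6S)-4-bromo-5,5-dimethyl-7-oxabicyclo[4.1.0]heptan-2-ol (epoxide cis to C4–OH and C2–Br)
Conditions: m-CPBA (1.3 equiv), CH2Cl2, 0 °C → rt
Reagents that add atoms: m-chloroperoxybenzoic acid, OOC(=O)c1cccc(Cl)c1
Why: In this Henbest hydroxyl-directed epoxidation, hydrogen bonding of the peracid to the pseudo-equatorial C4–OH delivers oxygen to the syn face of C5=C6 and sets both epoxide carbons.

Step 10
Reactants: 14 epoxy alcohol
Product: 15 (1R,2R,3R,5S)-5-bromo-3-chloro-4,4-dimethylcyclohexane-1,2-diol (C4–OH and C5–OH cis to C2–Br; C6–Cl trans)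
Conditions: TiCl(OiPr)3 (2 equiv), CH2Cl2, 0 °C → rt; aq. tartaric acid
Reagents that add atoms: chlorotitanium triisopropoxide, CC(C)O[Ti](Cl)(OC(C)C)OC(C)C
Why: In this titanium-assisted opening of a 2,3-epoxy alcohol at the carbon remote from the carbinol, anti SN2 attack at C6 is the trans-diaxial (Fürst–Plattner) path of the half-chair that keeps C2–Br and C4–O equatorial, whereas attack at C5 is retarded inductively by C4–O and would put three groups axial, so C6–Cl is set trans to C5–OH.

Step 11
Reactants: 15 chlorohydrin diol; 16 diethylphosphonoacetic acid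
Product: 17 (1R,2R,3R,5S)-5-bromo-3-chloro-2-hydroxy-4,4-dimethylcyclohexyl 2-(diethoxyphosphoryl)acetate (ester on C4–O)
Conditions: 16 (1.05 equiv), DCC (1.1 equiv), 4-dimethylaminopyridine (10 mol %), CH2Cl2, −20 → 0 °C
Reagents that add atoms: none
Why: Steglich esterification should acylate the equatorial C4–OH in preference to the axial C5–OH, which is flanked by C6–Cl and is syn-axial to a C1 methyl.

Step 12
Reactants: 17 C4 phosphonoacetate
Product: 18 (1R,3R,5S)-5-bromo-3-chloro-4,4-dimethyl-2-oxocyclohexyl 2-(diethoxyphosphoryl)acetate (C5 ketone)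
Conditions: Dess–Martin periodinane (1.3 equiv), CH2Cl2, rt
Reagents that add atoms: none
Why: Dess–Martin oxidation of the remaining secondary alcohol is non-basic, so C4–H and C6–H should not epimerise and the ester should not migrate.

Step 13
Reactants: 18 C5 ketone
Product: 19 (4S,6S,7aR)-6-bromo-4-chloro-5,5-dimethyl-5,6,7,7a-tetrahydro-1-benzofuran-2(4H)-one (butenolide C4–O–C8(=O)–C7=C5)
Conditions: LiCl (3 equiv), i-Pr2NEt (2 equiv), MeCN, 0 °C → rt
Reagents that add atoms: none
Why: The intramolecular Horner–Wadsworth–Emmons reaction under Masamune–Roush conditions deprotonates only the lithium-chelated phosphonoacetate, and since the new C5=C7 bond lies in a five-membered lactone C8 must end cis to C4 (the alkene geometry of the target); the axial C6 chloride is also the thermodynamically preferred epimer.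

Step 14
Reactants: 19 butenolide
Product: 21 (1R,2E,3S,5S)-5-bromo-3-chloro-2-(2-hydroxyethylidene)-4,4-dimethylcyclohexan-1-ol, via lactol 20 (not isolated)
Conditions: i-Bu2AlH (4 equiv), CH2Cl2, −78 → 0 °C; aq. potassium sodium tartrate
Reagents that add atoms: none
Why: Exhaustive i-Bu2AlH reduction of a butenolide runs through the lactol aluminate and its open hydroxy-enal form to the ene-1,4-diol by 1,2-hydride delivery, without touching the alkyl halides or the alkene geometry.

Step 15
Reactants: 21 ene-1,4-diol
Product: 22 C8 tert-butyldimethylsilyl ether of 21 (C4–OH free)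
Conditions: TBSCl (1.05 equiv), imidazole (2 equiv), CH2Cl2, 0 °C
Reagents that add atoms: tert-butyldimethylsilyl chloride, CC(C)(C)[Si](C)(C)Cl
Why: Silylation with one equivalent of TBSCl is selective for the primary allylic C8–OH over the hindered secondary C4–OH.

Step 16
Reactants: 22 C8 silyl ether
Product: 23 tert-butyl{(2E)-2-[(2S,4S,6S)-4-bromo-2,6-dichloro-3,3-dimethylcyclohexylidene]ethoxy}dimethylsilane
Conditions: PPh3 (1.5 equiv), Cl3CC(O)CCl3 (3 equiv), CH2Cl2, −20 → 0 °C
Reagents that add atoms: hexachloroacetone, ClC(Cl)(Cl)C(=O)C(Cl)(Cl)Cl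
Why: Appel-type chlorination with PPh3/hexachloroacetone, the variant known to turn secondary allylic alcohols into chlorides with inversion and little allylic transposition, displaces the C4 oxyphosphonium by SN2 from the face opposite C2–Br and so sets C4–Cl cis to C6–Cl.

Step 17
Reactants: 23 silyl ether dichloride
Product: 24 (2E)-2-[(2S,4S,6S)-4-bromo-2,6-dichloro-3,3-dimethylcyclohexylidene]ethan-1-ol
Conditions: HF·pyridine, pyridine, THF, 0 °C
Reagents that add atoms: none
Why: Fluoride cleavage of a primary TBS ether with buffered HF·pyridine is non-basic, so the two allylic chlorides should be neither eliminated nor substituted.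

Step 18
Reactants: 24 allylic alcohol
Product: 25 (1S,3S,4E,5S)-1-bromo-4-(2-bromoethylidene)-3,5-dichloro-2,2-dimethylcyclohexane
Conditions: CBr4 (1.3 equiv), PPh3 (1.3 equiv), CH2Cl2, −20 → 0 °C
Reagents that add atoms: carbon tetrabromide, BrC(Br)(Br)Br
Why: Appel bromination of a primary allylic alcohol proceeds by direct SN2 at C8 at low temperature, faster than halide exchange at the hindered secondary chlorides, and keeps the alkene geometry.

**Compound list**
1 | methyl methacrylate | C=C(C)C(=O)OC | starting material
2 | methyl 2,3-dibromo-2-methylpropanoate (racemic) | COC(=O)C(C)(Br)CBr | intermediate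
3 | methyl (E)-3-bromo-2-methylprop-2-enoate | Br/C=C(\C)C(=O)OC | intermediate
4 | (E)-3-bromo-2-methylprop-2-en-1-ol | Br/C=C(\C)CO | intermediate
5 | (E)-3-bromo-2-methylacrolein | Br/C=C(\C)C=O | intermediate
6 | trans-1-methoxy-3-(trimethylsilyloxy)buta-1,3-diene | CO/C=C/C(=C)O[Si](C)(C)C | starting material
7 | (1R,2S,6S)-6-bromo-2-methoxy-1-methyl-4-(trimethylsilyloxy)cyclohex-3-ene-1-carbaldehyde (OMe cis to CHO, Br trans; not isolated) | C[C@@]1(C=O)[C@@H](Br)CC(O[Si](C)(C)C)=C[C@@H]1OC | intermediate
8 | (1R,6S)-6-bromo-1-methyl-4-oxocyclohex-2-ene-1-carbaldehyde | C[C@@]1(C=O)[C@@H](Br)CC(=O)C=C1 | intermediate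
9 | N'-{(E)-[(1R,6S)-6-bromo-1-methyl-4-oxocyclohex-2-en-1-yl]methylidene}-4-methylbenzenesulfonohydrazide | C[C@@]1(/C=N/NS(=O)(=O)c2ccc(C)cc2)[C@@H](Br)CC(=O)C=C1 | intermediate
10 | N'-{(E)-[(1R,4R,6S)-6-bromo-4-hydroxy-1-methylcyclohex-2-en-1-yl]methylidene}-4-methylbenzenesulfonohydrazide | C[C@@]1(/C=N/NS(=O)(=O)c2ccc(C)cc2)[C@@H](Br)C[C@@H](O)C=C1 | intermediate
11 | N,O-bis(catecholboryl) tosylhydrazine from 10 (not isolated) | C[C@@]1(CN(B2Oc3ccccc3O2)NS(=O)(=O)c4ccc(C)cc4)[C@@H](Br)C[C@@H](OB5Oc6ccccc6O5)C=C1 | intermediate
12 | monoalkyl diazene, C1–CH2–N=NH (not isolated) | C[C@@]1(CN=N)[C@@H](Br)C[C@@H](O)C=C1 | intermediate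
13 | (1R,5S)-5-bromo-4,4-dimethylcyclohex-2-en-1-ol | CC1(C)[C@@H](Br)C[C@@H](O)C=C1 | intermediate
14 | (1R,2R,4S,6S)-4-bromo-5,5-dimethyl-7-oxabicyclo[4.1.0]heptan-2-ol | CC1(C)[C@@H](Br)C[C@@H](O)[C@H]2O[C@@H]12 | intermediate
15 | (1R,2R,3R,5S)-5-bromo-3-chloro-4,4-dimethylcyclohexane-1,2-diol | CC1(C)[C@@H](Br)C[C@@H](O)[C@@H](O)[C@@H]1Cl | intermediate
16 | diethylphosphonoacetic acid | OC(=O)CP(=O)(OCC)OCC | starting material
17 | (1R,2R,3R,5S)-5-bromo-3-chloro-2-hydroxy-4,4-dimethylcyclohexyl 2-(diethoxyphosphoryl)acetate | CC1(C)[C@@H](Br)C[C@@H](OC(=O)CP(=O)(OCC)OCC)[C@@H](O)[C@@H]1Cl | intermediate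
18 | (1R,3R,5S)-5-bromo-3-chloro-4,4-dimethyl-2-oxocyclohexyl 2-(diethoxyphosphoryl)acetate | CC1(C)[C@@H](Br)C[C@@H](OC(=O)CP(=O)(OCC)OCC)C(=O)[C@@H]1Cl | intermediate
19 | (4S,6S,7aR)-6-bromo-4-chloro-5,5-dimethyl-5,6,7,7a-tetrahydro-1-benzofuran-2(4H)-one | CC1(C)[C@@H](Br)C[C@H]2OC(=O)C=C2[C@@H]1Cl | intermediate
20 | lactol of 19 (C8 hemiacetal, either anomer; not isolated) | CC1(C)[C@@H](Br)C[C@H]2OC(O)C=C2[C@@H]1Cl | intermediate
21 | (1R,2E,3S,5S)-5-bromo-3-chloro-2-(2-hydroxyethylidene)-4,4-dimethylcyclohexan-1-ol | CC1(C)[C@@H](Br)C[C@@H](O)/C(=C\CO)[C@@H]1Cl | intermediate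
22 | C8 tert-butyldimethylsilyl ether of 21 | CC1(C)[C@@H](Br)C[C@@H](O)/C(=C\CO[Si](C)(C)C(C)(C)C)[C@@H]1Cl | intermediate
23 | tert-butyl{(2E)-2-[(2S,4S,6S)-4-bromo-2,6-dichloro-3,3-dimethylcyclohexylidene]ethoxy}dimethylsilane | CC1(C)[C@@H](Br)C[C@H](Cl)/C(=C\CO[Si](C)(C)C(C)(C)C)[C@@H]1Cl | intermediate
24 | (2E)-2-[(2S,4S,6S)-4-bromo-2,6-dichloro-3,3-dimethylcyclohexylidene]ethan-1-ol | CC1(C)[C@@H](Br)C[C@H](Cl)/C(=C\CO)[C@@H]1Cl | intermediate
25 | (1S,3S,4E,5S)-1-bromo-4-(2-bromoethylidene)-3,5-dichloro-2,2-dimethylcyclohexane | CC1(C)[C@@H](Br)C[C@H](Cl)/C(=C\CBr)[C@@H]1Cl | target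

**Step count:** 18 steps in total. The longest linear sequence is 18 steps, from methyl methacrylate; 6 and 16 are bought.

**Three steps most likely to fail**

Step 5. The diene may add to the formyl C=O (hetero-cycloaddition or Mukaiyama aldol path) instead of the trisubstituted C=C. The trimethylsilyl group may pass to the triflimide counter-ion and start an achiral silicon-Lewis-acid background reaction that erodes the enantiomeric purity. The acidic catalyst may also protodesilylate the diene before the sluggish dienophile reacts.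
The fallback sets out from 5 and comes back at 8, and gives up both the acid-labile diene and the cationic Lewis acid.
- Compound 5 is combined at −78 °C in toluene with commercial trans-3-(tert-butyldimethylsilyloxy)-N,N-dimethylbuta-1,3-dien-1-amine, a much more nucleophilic diene known to add to 2-substituted enals at that temperature.
- Catalysis is by hydrogen bonding, using one enantiomer (chosen for the 2S sense) of 2,2-dimethyl-α,α,α',α'-tetra(1-naphthyl)-1,3-dioxolane-4,5-dimethanol.
- This gives the amino silyl enol ether cycloadduct F1. HF in MeCN then removes the silyl group and eliminates dimethylamine to give 8.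

Step 10. Chloride may be too slow at the neopentyl-type C6, so that attack at C5 or a Lewis-acid-induced 1,2-shift of a C1 methyl takes over.
The fallback sets out from 14 and comes back at 17.
- The C4–OH is acylated first with 16 (DCC, 4-dimethylaminopyridine) to give the epoxy phosphonoacetate F2.
- The epoxide is then opened with HCl in Et2O/CHCl3 at 0 °C, without any chelating metal.
- The stronger electron withdrawal of the acyloxy group deactivates C5 further. Control passes from chelation to the inductive and trans-diaxial bias, and the selective mono-acylation of step 11 is no longer needed.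

Step 16. The activated allylic alcohol may ionise, with loss of clean inversion, attack of chloride at C7 (allylic transposition) or elimination toward C3. The incoming chloride is also repelled by the syn C6 chloride.
The fallback sets out from 19 and comes back at 24.
- The butenolide is opened with Me2AlN(OMe)Me (from AlMe3 and MeONHMe·HCl, CH2Cl2, 0 °C) to the γ-hydroxy N-methoxy-N-methyl enamide F3, which is used at once to forestall relactonisation.
- PPh3/hexachloroacetone now acts on an allylic alcohol whose alkene is conjugated to a carbonyl group. Ionisation and attack at C7 are therefore disfavoured, and direct SN2 with inversion should give the chloro enamide F4.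
- i-Bu2AlH at −78 °C gives the enal F5, and NaBH4/CeCl3·7H2O in MeOH reduces it to 24. The silyl protection and deprotection steps drop out.

**Further compounds**
F1 | step 5 | (1R,2S,6S)-6-bromo-2-(dimethylamino)-1-methyl-4-(tert-butyldimethylsilyloxy)cyclohex-3-ene-1-carbaldehyde | C[C@@]1(C=O)[C@@H](Br)CC(O[Si](C)(C)C(C)(C)C)=C[C@@H]1N(C)C
F2 | step 10 | (1R,2R,4S,6S)-4-bromo-5,5-dimethyl-7-oxabicyclo[4.1.0]heptan-2-yl 2-(diethoxyphosphoryl)acetate | CC1(C)[C@@H](Br)C[C@@H](OC(=O)CP(=O)(OCC)OCC)[C@H]2O[C@@H]12
F3 | step 16 | (2E)-2-[(2S,4S,6R)-4-bromo-2-chloro-6-hydroxy-3,3-dimethylcyclohexylidene]-N-methoxy-N-methylacetamide | CC1(C)[C@@H](Br)C[C@@H](O)/C(=C\C(=O)N(C)OC)[C@@H]1Cl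
F4 | step 16 | (2E)-2-[(2S,4S,6S)-4-bromo-2,6-dichloro-3,3-dimethylcyclohexylidene]-N-methoxy-N-methylacetamide | CC1(C)[C@@H](Br)C[C@H](Cl)/C(=C\C(=O)N(C)OC)[C@@H]1Cl
F5 | step 16 | (2E)-2-[(2S,4S,6S)-4-bromo-2,6-dichloro-3,3-dimethylcyclohexylidene]acetaldehyde | CC1(C)[C@@H](Br)C[C@H](Cl)/C(=C\C=O)[C@@H]1Cl
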